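Ring A (C1–C5, C10; eremophilane numbering) is assembled in one flask by a formal [3+3] radical annulation across the quaternary carbon C5 of a ring B enone. C5 carries both acceptor arms: C10, the β-carbon of the enone, and C4, an ethynyl carbon. A 3-oxopropyl radical (C1–C2–C3, from 3-(phenylselanyl)propanal) adds to C10 anti to the C5 methyl group; stannyl radical addition to the alkyne then closes C4 onto the aldehyde carbon C3. The precursor is (S)-4-ethynyl-4-methylcyclohex-2-enone, made by an enantioselective Diels–Alder reaction. Directed hydrogenation, Rubottom oxidation, α-alkenylation and double angeloylation complete the synthesis.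

Key step: step 4

Remark on numbering: eremophilane numbering is used throughout. Ring A = C1, C2, C3, C4, C5, C10; ring B = C5, C6, C7, C8, C9, C10; C14 = methyl on C5; C15 = methyl on C4; C11–C13 = isopropenyl on C7; β = the face of the C5 methyl group. The target is the 3α,9β-diester with 4β,5β-methyls, 7β-isopropenyl and 10β-H (cis-fused), i.e. 3R,4R,5R,7R,9R,10S.

Assumption: the (R,R)-configured diol catalyst of step 1 is taken to deliver (S)-4; if the sense of induction is the opposite, the (S,S)-diol is used instead.

Step 1
Reactants: 1 (E)-3-(tert-butyldimethylsilyloxy)-N,N-dimethylbuta-1,3-dien-1-amine; 2 methacrolein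
Product: 4 (S)-1-methyl-4-oxocyclohex-2-ene-1-carbaldehyde, via cycloadduct 3 (not isolated)
Conditions: (R,R)-1-naphthyl-TADDOL (20 mol%), toluene, −78 °C; then HF, MeCN, 0 °C
Reagents that add atoms: none
Why: Hydrogen-bond-catalysed enantioselective Diels–Alder reaction of the aminosiloxydiene with the α-substituted acrolein, in which the chiral diol bound to the aldehyde shields one face and so sets the quaternary C5 stereocentre; HF then cleaves the silyl enol ether and eliminates dimethylamine to unveil the enone.

Step 2
Reactants: 4 (S)-1-methyl-4-oxocyclohex-2-ene-1-carbaldehyde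
Product: 5 (S)-4-ethynyl-4-methylcyclohex-2-en-1-one
Conditions: dimethyl (1-diazo-2-oxopropyl)phosphonate, K2CO3, MeOH, 0 °C to rt
Reagents that add atoms: dimethyl (1-diazo-2-oxopropyl)phosphonate, COP(=O)(OC)C(=[N+]=[N-])C(C)=O
Why: Seyferth–Gilbert homologation with the diazomethylphosphonate generated in situ should turn the non-enolizable aldehyde into the terminal alkyne (C4≡C15) without touching C5.

Step 3
Reactants: 6 acrolein; 7 benzeneselenol
Product: 8 3-(phenylselanyl)propanal
Conditions: CH2Cl2, 0 °C
Reagents that add atoms: none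
Why: Conjugate (seleno-Michael) addition of the soft selenol to acrolein gives a storable precursor of the 3-oxopropyl radical.

Step 4
Reactants: 5 (S)-4-ethynyl-4-methylcyclohex-2-en-1-one; 8 3-(phenylselanyl)propanal
Product: 11 3α-hydroxy-5β-methyl-4-methylidene-10βH-decalin-8-one (cis-fused), via keto aldehyde 9 (not isolated), via vinylstannane 10 (not isolated)
Conditions: Bu3SnH (slow addition), AIBN, PhH, 80 °C; then more Bu3SnH, AIBN, 80 °C; then HCl, Et2O, 0 °C
Reagents that add atoms: none
Why: Proposed new method: two tin hydride radical chains run one after the other in the same flask; Bu3Sn• first abstracts the phenylselanyl group of 8, the nucleophilic 3-oxopropyl radical adds to the enone carbon C10 of 5 (Giese reaction) and the α-keto radical is reduced to give 9, then Bu3Sn• adds to the terminal alkyne carbon C15 and the resulting C4 vinyl radical closes ring A onto the aldehyde carbon C3 (alkoxyl radical reduced by Bu3SnH) to give 10, which is protodestannylated to 11. The closest known reaction types are the tin-mediated Giese addition of alkyl selenides to cyclohexenones and the stannyl-radical-induced cyclization of alkynyl aldehydes; their combination as a [3+3] radical annulation is untested. Ring A closes in a 6-exo-trig mode onto the C=O bond, and the alternative path through the O-stannyl ketyl radical at C3 attacking C4 in a 6-exo-dig mode would lead to the same alcohol. C10 is set by attack anti to the C5 methyl group, on the face of the small, linear ethynyl group, which makes C1 and C4 cis and the ring fusion cis; C3 is set in a chair-like transition state in which the alkenyl arm is axial on ring B and the carbonyl oxygen sits equatorial on the forming ring A, away from the syn-axial C5 methyl group. The step needs selenide abstraction to outrun irreversible hydrostannation of the alkyne, which the fast selenium transfer, the reversibility of stannyl radical addition to alkynes and the slow addition of Bu3SnH should secure.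

Step 5
Reactants: 11 3α-hydroxy-5β-methyl-4-methylidene-10βH-decalin-8-one
Product: 12 3α-hydroxy-4β,5β-dimethyl-10βH-decalin-8-one
Conditions: [Ir(cod)(PCy3)(py)]PF6 (cat.), H2 (1 atm), CH2Cl2, rt
Reagents that add atoms: none
Why: Hydroxyl-directed hydrogenation: the cationic iridium catalyst binds the C3 hydroxyl and should deliver H2 to the same (α) face of the exocyclic alkene, so that the new C15 methyl at C4 ends trans to the hydroxyl and cis to the C5 methyl (4β).

Step 6
Reactants: 12 3α-hydroxy-4β,5β-dimethyl-10βH-decalin-8-one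
Product: 14 3α,9β-bis(triethylsilyloxy)-4β,5β-dimethyl-10βH-decalin-8-one, via silyl enol ether 13 (not isolated)
Conditions: Et3SiOTf (at least two equivalents), Et3N, CH2Cl2, rt; then mCPBA, NaHCO3, −20 °C
Reagents that add atoms: triethylsilyl trifluoromethanesulfonate (first equivalent, silylates the C3 hydroxyl), CC[Si](CC)(CC)OS(=O)(=O)C(F)(F)F; triethylsilyl trifluoromethanesulfonate (second equivalent, forms the enol ether and ends on the C9 oxygen), CC[Si](CC)(CC)OS(=O)(=O)C(F)(F)F; 3-chloroperoxybenzoic acid, OOC(=O)c1cccc(Cl)c1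
Why: Rubottom oxidation of the thermodynamic silyl enol ether: cis-fused 2-decalones of this type enolize toward the ring fusion (C9) under equilibrating silylation, the peracid should attack the C8=C9 bond from the β face opposite the axial C5–C4 bond, and silyl migration gives the 9β-silyloxy ketone, while a first equivalent of the silyl triflate caps the C3 hydroxyl in the same pot.

Step 7
Reactants: 14 3α,9β-bis(triethylsilyloxy)-4β,5β-dimethyl-10βH-decalin-8-one; 15 2-bromopropene
Product: 16 3α,9β-bis(triethylsilyloxy)-10βH-eremophil-11-en-8-one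
Conditions: LiN(SiMe3)2, THF, −78 °C; Pd2(dba)3, P(t-Bu)3, rt; AcOH quench at −78 °C; then Et3N, CH2Cl2, rt
Reagents that add atoms: none
Why: Palladium-catalysed α-alkenylation of the kinetic lithium enolate, which should form at the unhindered C7 methylene and not at the silyloxy-bearing C9 methine; C7 is epimerizable and the brief amine treatment is expected to leave the isopropenyl group equatorial (7β).

Step 8
Reactants: 16 3α,9β-bis(triethylsilyloxy)-10βH-eremophil-11-en-8-one
Product: 17 3α,9β-dihydroxy-10βH-eremophil-11-en-8-one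
Conditions: HF·pyridine, pyridine, THF, 0 °C to rt
Reagents that add atoms: none
Why: Fluoride cleavage of both triethylsilyl ethers under buffered conditions that should leave the β,γ-unsaturated ketone and the α-ketol untouched.

Step 9
Reactants: 17 3α,9β-dihydroxy-10βH-eremophil-11-en-8-one; 18 angelic acid (two equivalents, one for each hydroxyl)
Product: 20 3α,9β-bis(angeloyloxy)-10βH-eremophil-11-en-8-one (CNP0174755.1), via mixed anhydride 19 (not isolated)
Conditions: 18 (slight excess over two equivalents), 2,4,6-trichlorobenzoyl chloride, Et3N, toluene, rt; then 17, 80 °C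
Reagents that add atoms: angelic acid (the second equivalent of 18), OC(=O)/C(C)=C\C
Why: Yamaguchi-type esterification in which each of the two secondary hydroxyls (C3 and C9) is acylated by one molecule of the mixed anhydride of angelic acid, so two equivalents of acid are consumed; it is run without a nucleophilic catalyst so that the (Z)-alkene should not isomerize to the tiglate.

Compound list
1 | (E)-3-(tert-butyldimethylsilyloxy)-N,N-dimethylbuta-1,3-dien-1-amine | C=C(O[Si](C)(C)C(C)(C)C)/C=C/N(C)C | starting material
2 | methacrolein | C=C(C)C=O | starting material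
3 | endo cycloadduct, 2-(dimethylamino)-1-methyl-4-(tert-butyldimethylsilyloxy)cyclohex-3-ene-1-carbaldehyde (CHO and NMe2 cis) | O=C[C@@]1(C)CCC(O[Si](C)(C)C(C)(C)C)=C[C@H]1N(C)C | intermediate (not isolated)
4 | (S)-1-methyl-4-oxocyclohex-2-ene-1-carbaldehyde | O=C[C@]1(C)C=CC(=O)CC1 | intermediate
5 | (S)-4-ethynyl-4-methylcyclohex-2-en-1-one | C#C[C@]1(C)C=CC(=O)CC1 | intermediate
6 | acrolein | C=CC=O | starting material
7 | benzeneselenol | [SeH]c1ccccc1 | starting material
8 | 3-(phenylselanyl)propanal | O=CCC[Se]c1ccccc1 | intermediate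
9 | 3-[(1R,2S)-2-ethynyl-2-methyl-5-oxocyclohexyl]propanal (side chain and ethynyl cis) | O=C1CC[C@](C)(C#C)[C@H](CCC=O)C1 | intermediate (not isolated)
10 | 3α-hydroxy-5β-methyl-4-(tributylstannylmethylidene)-10βH-decalin-8-one (alkene geometry not defined) | O=C1CC[C@@]2(C)[C@H](CC[C@@H](O)C2=C[Sn](CCCC)(CCCC)CCCC)C1 | intermediate (not isolated)
11 | 3α-hydroxy-5β-methyl-4-methylidene-10βH-decalin-8-one | O=C1CC[C@@]2(C)[C@H](CC[C@@H](O)C2=C)C1 | intermediate
12 | 3α-hydroxy-4β,5β-dimethyl-10βH-decalin-8-one | O=C1CC[C@@]2(C)[C@H](CC[C@@H](O)[C@@H]2C)C1 | intermediate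
13 | 3α,8-bis(triethylsilyloxy)-4β,5β-dimethyl-10βH-decal-8-ene (C8=C9 silyl enol ether) | CC[Si](CC)(CC)OC=1CC[C@@]2(C)[C@H](CC[C@@H](O[Si](CC)(CC)CC)[C@@H]2C)C=1 | intermediate (not isolated)
14 | 3α,9β-bis(triethylsilyloxy)-4β,5β-dimethyl-10βH-decalin-8-one | O=C1CC[C@@]2(C)[C@H](CC[C@@H](O[Si](CC)(CC)CC)[C@@H]2C)[C@H]1O[Si](CC)(CC)CC | intermediate
15 | 2-bromopropene | C=C(C)Br | starting material
16 | 3α,9β-bis(triethylsilyloxy)-10βH-eremophil-11-en-8-one | C=C(C)[C@H]1C[C@@]2(C)[C@H](CC[C@@H](O[Si](CC)(CC)CC)[C@@H]2C)[C@@H](O[Si](CC)(CC)CC)C1=O | intermediate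
17 | 3α,9β-dihydroxy-10βH-eremophil-11-en-8-one | C=C(C)[C@H]1C[C@@]2(C)[C@H](CC[C@@H](O)[C@@H]2C)[C@@H](O)C1=O | intermediate
18 | angelic acid, (Z)-2-methylbut-2-enoic acid | OC(=O)/C(C)=C\C | starting material
19 | angelic 2,4,6-trichlorobenzoic anhydride | O=C(OC(=O)/C(C)=C\C)c1c(Cl)cc(Cl)cc1Cl | intermediate (not isolated)
20 | 3α,9β-bis(angeloyloxy)-10βH-eremophil-11-en-8-one, (3R,4R,5R,7R,9R,10S) | C=C(C)[C@H]1C[C@@]2(C)[C@H](CC[C@@H](OC(=O)/C(C)=C\C)[C@@H]2C)[C@@H](OC(=O)/C(C)=C\C)C1=O | target

Total step count: 9. Longest linear sequence: 8 steps (steps 1, 2 and 4 to 9; step 3 prepares the radical precursor).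

Steps most likely to fail

Step 4 (Proposed new method). The alkyne may be hydrostannated before the Giese addition has taken place, the 3-oxopropyl radical may be reduced before it adds, the addition may occur on the wrong face of the enone, or the vinyl radical may abstract hydrogen from C2 in place of closing the ring. Fallback by known chemistry, setting out from 5 and returning at 11: CuBr·SMe2-catalysed conjugate addition of 2-(1,3-dioxolan-2-yl)ethylmagnesium bromide to 5 (Me3SiCl, THF, −78 °C, with an extra equivalent of the Grignard reagent to cover any deprotonation of the alkyne C–H), again anti to the C5 methyl group, would give (3R,4S)-3-[2-(1,3-dioxolan-2-yl)ethyl]-4-ethynyl-4-methylcyclohexan-1-one F1. Aqueous HCl in acetone would unmask the aldehyde 9. Nickel-catalysed reductive cyclization of the alkynyl aldehyde (Ni(cod)2, 1,3-dimesitylimidazol-2-ylidene, Et3SiH, THF) would close ring A as 3α-(triethylsilyloxy)-5β-methyl-4-methylidene-10βH-decalin-8-one F2, and Bu4NF would give 11.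

Step 7. The hindered enolate may couple sluggishly, and the isopropenyl double bond may migrate into conjugation with the ketone under the basic conditions. Fallback setting out from 14 and returning at 16: the kinetic lithium enolate of 14 (LiN(i-Pr)2, THF, −78 °C) would be added to acetone to give the aldol 7β-(2-hydroxypropan-2-yl)-3α,9β-bis(triethylsilyloxy)-4β,5β-dimethyl-10βH-decalin-8-one F3, with the bulky carbinol equatorial. Dehydration of the tertiary alcohol toward a methyl group (SOCl2, pyridine, 0 °C) would then give 16 without base-mediated equilibration at C7.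

Step 6. Enolization may not be selective for C9, so that oxidation also occurs at C7, or the peracid may approach from the α face. Fallback setting out from 12 and returning at 14: silylation of 12 (Et3SiOTf, 2,6-lutidine) would give 3α-(triethylsilyloxy)-4β,5β-dimethyl-10βH-decalin-8-one F4. Kinetic enolization away from the ring fusion (LiN(i-Pr)2, Me3SiCl, −78 °C) would give the C7=C8 trimethylsilyl enol ether F5, and Saegusa–Ito oxidation (Pd(OAc)2, MeCN) the 3α-(triethylsilyloxy)-4β,5β-dimethyl-10βH-decal-6-en-8-one F6, in which only C9 can be enolized. LiN(SiMe3)2 followed by 2-(phenylsulfonyl)-3-phenyloxaziridine would give the 9β-hydroxy enone F7. Hydrogenation (H2, Pd/C, EtOAc) would give 9β-hydroxy-3α-(triethylsilyloxy)-4β,5β-dimethyl-10βH-decalin-8-one F8, and Et3SiOTf with 2,6-lutidine would give 14.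

Further compounds
F1 | step 4 | (3R,4S)-3-[2-(1,3-dioxolan-2-yl)ethyl]-4-ethynyl-4-methylcyclohexan-1-one | O=C1CC[C@](C)(C#C)[C@H](CCC2OCCO2)C1
F2 | step 4 | 3α-(triethylsilyloxy)-5β-methyl-4-methylidene-10βH-decalin-8-one | O=C1CC[C@@]2(C)[C@H](CC[C@@H](O[Si](CC)(CC)CC)C2=C)C1
F3 | step 7 | 7β-(2-hydroxypropan-2-yl)-3α,9β-bis(triethylsilyloxy)-4β,5β-dimethyl-10βH-decalin-8-one | CC(C)(O)[C@H]1C[C@@]2(C)[C@H](CC[C@@H](O[Si](CC)(CC)CC)[C@@H]2C)[C@@H](O[Si](CC)(CC)CC)C1=O
F4 | step 6 | 3α-(triethylsilyloxy)-4β,5β-dimethyl-10βH-decalin-8-one | O=C1CC[C@@]2(C)[C@H](CC[C@@H](O[Si](CC)(CC)CC)[C@@H]2C)C1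
F5 | step 6 | 3α-(triethylsilyloxy)-8-(trimethylsilyloxy)-4β,5β-dimethyl-10βH-decal-7-ene | C[Si](C)(C)OC1=CC[C@@]2(C)[C@H](CC[C@@H](O[Si](CC)(CC)CC)[C@@H]2C)C1
F6 | step 6 | 3α-(triethylsilyloxy)-4β,5β-dimethyl-10βH-decal-6-en-8-one | O=C1C=C[C@@]2(C)[C@H](CC[C@@H](O[Si](CC)(CC)CC)[C@@H]2C)C1
F7 | step 6 | 9β-hydroxy-3α-(triethylsilyloxy)-4β,5β-dimethyl-10βH-decal-6-en-8-one | O=C1C=C[C@@]2(C)[C@H](CC[C@@H](O[Si](CC)(CC)CC)[C@@H]2C)[C@H]1O
F8 | step 6 | 9β-hydroxy-3α-(triethylsilyloxy)-4β,5β-dimethyl-10βH-decalin-8-one | O=C1CC[C@@]2(C)[C@H](CC[C@@H](O[Si](CC)(CC)CC)[C@@H]2C)[C@H]1O
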